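**Strategy.** The cycloheptenone ring (C1 = CH carrying the acetonyl group, C2 = ketone, C3=C4 = enone with CH2OH on C3, C5 = CH2, C6 = quaternary carbon, C7 = CH carrying the enol ester) is disconnected at C3: a cyclohexane made of C1, C2, C4, C5, C6 and C7 plus one inserted carbon. An asymmetric Diels–Alder reaction sets C6 and C7 and leaves a silyl enol ether whose C2=C4 bond marks the insertion site. Cyclopropanation and the key FeCl3-mediated oxidative opening of the resulting 1-silyloxybicyclo[4.1.0]heptane enlarge the ring to the seven-membered C3=C4 enone in one operation. C1 and C3 are then functionalised through the enone.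

Key step: step 7

Assumption: the sense of induction in step 3 is taken from the formyl C–H···O model for α-substituted enals bound to the oxazaborolidinium ion; should 6 form as its mirror image, the (S)-catalyst is used instead.

The atom labels C1–C7 of the target ring are used for all intermediates.

Step 1
Reactants: 1 3-(triisopropylsilyl)prop-2-ynal; 2 2-(triphenylphosphoranylidene)propanal
Product: 3 (E)-2-methyl-5-(triisopropylsilyl)pent-2-en-4-ynal
Conditions: toluene, 80 °C
Reagents that add atoms: none
Why: Wittig olefination with a formyl-stabilised ylide should give the (E)-enal, in which the alkynyl group is cis to the methyl group, as needed for the C6/C7 relationship.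

Step 2
Reactants: 4 but-3-en-2-one
Product: 5 2-(triisopropylsilyloxy)buta-1,3-diene
Conditions: TIPSOTf, Et3N, Et2O, 0 °C → rt
Reagents that add atoms: triisopropylsilyl trifluoromethanesulfonate, CC(C)[Si](OS(=O)(=O)C(F)(F)F)(C(C)C)C(C)C
Why: Soft enolisation and O-silylation of the enone, which can enolise only at its methyl group, should give the 2-silyloxydiene.

Step 3
Reactants: 3 (E)-2-methyl-5-(triisopropylsilyl)pent-2-en-4-ynal; 5 2-(triisopropylsilyloxy)buta-1,3-diene
Product: 6 (1S,6S)-1-methyl-4-(triisopropylsilyloxy)-6-[(triisopropylsilyl)ethynyl]cyclohex-3-ene-1-carbaldehyde (methyl on C6 cis to alkynyl on C7)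
Conditions: (R)-B-(o-tolyl)oxazaborolidine from (R)-α,α-diphenylprolinol, C24H24BNO (20 mol%), HN(SO2CF3)2 (20 mol%), CH2Cl2, −78 → −40 °C
Reagents that add atoms: none
Why: Catalytic enantioselective Diels–Alder reaction of an α-substituted enal on a chiral oxazaborolidinium Lewis acid: the silyloxy group directs the "para" regiochemistry (bonds C1–C7 and C5–C6, enol ether C2=C4), suprafacial addition transfers the (E)-geometry of 3 so that methyl (C6) and alkynyl (C7) are cis, and the catalyst shields one face of the s-trans enal and so fixes the absolute configuration of both centres.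

Step 4
Reactants: 6 Diels–Alder aldehyde
Product: 7 vinyl silyl enol ether (C6 bears methyl and vinyl; C7 bears the silylethynyl group cis to methyl)
Conditions: Ph3PCH3Br, KOtBu, THF, 0 °C → rt
Reagents that add atoms: methyltriphenylphosphonium bromide, C[P+](c1ccccc1)(c1ccccc1)c1ccccc1.[Br-]
Why: Wittig methylenation of a non-enolisable neopentyl aldehyde should proceed without risk to either stereocentre.

Step 5
Reactants: 7 vinyl silyl enol ether
Product: 8 4-methyl-1-(triisopropylsilyloxy)-3-[(triisopropylsilyl)ethynyl]-4-vinylbicyclo[4.1.0]heptane (C6 and C7 as in 6; both cis-fused cyclopropane diastereomers)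
Conditions: Et2Zn, CH2I2, CH2Cl2, 0 °C → rt
Reagents that add atoms: diiodomethane, ICI
Why: Furukawa–Simmons–Smith cyclopropanation, in which the electrophilic zinc carbenoid should react with the electron-rich silyl enol ether much faster than with the hindered vinyl group or the silylalkyne; the new CH2 is C3, and both diastereomers converge in step 7.

Step 6
Reactants: 8 vinyl siloxybicycloheptane; 9 9-borabicyclo[3.3.1]nonane; 10 1-bromo-2-methylprop-1-ene
Product: 12 4-methyl-4-(4-methylpent-3-enyl)-1-(triisopropylsilyloxy)-3-[(triisopropylsilyl)ethynyl]bicyclo[4.1.0]heptane, via alkylborane 11 (not isolated)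
Conditions: 9-BBN, THF, 0 °C → rt; then 10, Pd(dppf)Cl2 (5 mol%), AsPh3, Cs2CO3, DMF/H2O, rt
Reagents that add atoms: none
Why: Anti-Markovnikov hydroboration of the only terminal alkene followed by B-alkyl Suzuki–Miyaura coupling should build the 4-methylpent-3-enyl chain on C6, while the siloxycyclopropane and the bulky silylalkyne stay inert.

Step 7
Reactants: 12 homoprenyl siloxybicycloheptane
Product: 14 5-methyl-5-(4-methylpent-3-enyl)-6-[(triisopropylsilyl)ethynyl]cyclohept-2-en-1-one (C6 and C7 as in 6), via β-chloro ketone 13 (not isolated)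
Conditions: FeCl3, DMF, 0 °C → rt; then NaOAc, MeOH, 65 °C
Reagents that add atoms: FeCl3, Cl[Fe](Cl)Cl (chlorine of 13 only; no atom of it remains in 14)
Why: Ito–Saegusa oxidative ring enlargement: trivalent iron oxidises the electron-rich siloxycyclopropane by single-electron transfer, the silyl group leaves as TIPSCl, and the cyclopropyloxy radical undergoes β-scission of the C2–C4 bond shared by both rings to give the ring-enlarged C4 radical, which takes chlorine from FeCl3 (13); acetate then removes HCl by E1cB elimination to give the conjugated C3=C4 enone. The closest known reaction type is the FeCl3 ring expansion of 1-silyloxybicyclo[n.1.0]alkanes to cycloalk-2-enones. The seven-membered ring is formed by fragmentation of the zero-atom bridge of the bicyclo[4.1.0]heptane (one-carbon ring enlargement), not by an end-to-end cyclisation. No stereocentre is created in 14 (the chlorinated C4 of 13 is lost again), and C6 and C7 are not touched. The step needs regioselective cleavage of C2–C4 instead of C2–C3, which the more stable secondary radical and the Diels–Alder-derived position of the silyloxy group should secure, and chemoselectivity over the trisubstituted alkene and the alkyne, which fast chlorine transfer and the tempered Lewis acidity of FeCl3 in DMF should secure.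

Step 8
Reactants: 14 cycloheptenone; 15 2-(chloromethyl)-3,5-dioxahex-1-ene
Product: 17 7-[2-(methoxymethoxy)allyl]-5-methyl-5-(4-methylpent-3-enyl)-6-[(triisopropylsilyl)ethynyl]cyclohept-2-en-1-one (C1 epimers; mainly 1,7-trans expected), via lithium enolate 16 (not isolated)
Conditions: LDA, THF, −78 °C; then 15, Bu4NI (cat.), DMPU, −78 → −20 °C
Reagents that add atoms: lithium diisopropylamide, [Li]N(C(C)C)C(C)C (lithium of 16 only)
Why: Kinetic α'-deprotonation of the enone at C1 and C-alkylation of the cross-conjugated enolate with an allylic chloride that is a masked acetonyl group; the configuration at C1 is not yet controlled and is set in step 11.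

Step 9
Reactants: 17 C1-alkylated cycloheptenone
Product: 18 2-(hydroxymethyl)-7-[2-(methoxymethoxy)allyl]-5-methyl-5-(4-methylpent-3-enyl)-6-[(triisopropylsilyl)ethynyl]cyclohept-2-en-1-one (C1 epimers)
Conditions: aq. HCHO, DMAP, THF/H2O, rt
Reagents that add atoms: formaldehyde, C=O
Why: Morita–Baylis–Hillman reaction, in which DMAP adds to C4, the C3 enolate adds to formaldehyde and elimination of the amine restores the C3=C4 bond with CH2OH on C3.

Step 10
Reactants: 18 hydroxymethyl enone
Product: 19 6-ethynyl-2-(hydroxymethyl)-7-[2-(methoxymethoxy)allyl]-5-methyl-5-(4-methylpent-3-enyl)cyclohept-2-en-1-one (C1 epimers)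
Conditions: TBAF, THF, 0 °C → rt
Reagents that add atoms: none
Why: Fluoride-mediated protodesilylation of the alkynylsilane; C1 is still unset, so the basic medium does no harm.

Step 11
Reactants: 19 terminal alkyne
Product: 22 6-ethynyl-2-(hydroxymethyl)-5-methyl-5-(4-methylpent-3-enyl)-7-(2-oxopropyl)cyclohept-2-en-1-one with acetonyl (C1), ethynyl (C7) and methyl (C6) all cis, via trilithio enolate 20 (not isolated), via cis enol ether 21 (not isolated)
Conditions: LDA (3.3 equiv), THF, −78 °C; inverse quench into AcOH/THF, −78 °C; then 1 M HCl, THF, 0 °C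
Reagents that add atoms: lithium diisopropylamide, [Li]N(C(C)C)C(C)C (lithium of 20 only); water, O (carbonyl oxygen of the methyl ketone on hydrolysis)
Why: Kinetic protonation of an enolate followed by enol ether hydrolysis: deprotonation makes C1 trigonal, A(1,2) strain with the C1 side chain should place the C7 ethynyl group pseudo-axial, and C-protonation anti to it (stereoelectronically preferred axial attack) should give the 1,7-cis isomer, after which dilute acid converts the methoxymethyl enol ether into the methyl ketone.

Step 12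
Reactants: 22 all-cis diketone alkyne; 23 3-methylbut-2-enoic acid
Product: 24 (Z)-enol 3-methylbut-2-enoate of the C7 side chain (target lacking only the hydroperoxide; side chain on C6 is 4-methylpent-3-enyl)
Conditions: Ru(η3-2-methylallyl)2(Ph2P(CH2)4PPh2) (3 mol%), toluene, 65 °C
Reagents that add atoms: none
Why: Ruthenium-catalysed anti-Markovnikov addition of a carboxylic acid to a terminal alkyne through a divalent ruthenium vinylidene, which should give the (Z)-enol ester under neutral conditions that leave C1 untouched.

Step 13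
Reactants: 24 (Z)-enol ester
Product: 25 target CNP0283385.3 ((1R,6S,7S) in the ring labels used here)
Conditions: O2, tetraphenylporphyrin (cat.), visible light, CH2Cl2, 0 °C
Reagents that add atoms: dioxygen, O=O
Why: Schenck ene reaction of singlet oxygen with the only electron-rich trisubstituted alkene, in which abstraction of an allylic CH2 hydrogen should give the tertiary hydroperoxide with the (E)-double bond, to be separated from the secondary regioisomer; the enone, enol ester and senecioate alkenes are too electron-poor to react.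

**Compound list**

1 | 3-(triisopropylsilyl)prop-2-ynal | O=CC#C[Si](C(C)C)(C(C)C)C(C)C | starting material
2 | 2-(triphenylphosphoranylidene)propanal | CC(C=O)=P(c1ccccc1)(c1ccccc1)c1ccccc1 | starting material
3 | (E)-2-methyl-5-(triisopropylsilyl)pent-2-en-4-ynal | O=C/C(C)=C/C#C[Si](C(C)C)(C(C)C)C(C)C | intermediate
4 | but-3-en-2-one | CC(=O)C=C | starting material
5 | 2-(triisopropylsilyloxy)buta-1,3-diene | C=CC(=C)O[Si](C(C)C)(C(C)C)C(C)C | intermediate
6 | (1S,6S)-1-methyl-4-(triisopropylsilyloxy)-6-[(triisopropylsilyl)ethynyl]cyclohex-3-ene-1-carbaldehyde | C1C(O[Si](C(C)C)(C(C)C)C(C)C)=CC[C@](C)(C=O)[C@H]1C#C[Si](C(C)C)(C(C)C)C(C)C | intermediate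
7 | vinyl silyl enol ether (methylenation product of 6) | C1C(O[Si](C(C)C)(C(C)C)C(C)C)=CC[C@](C)(C=C)[C@H]1C#C[Si](C(C)C)(C(C)C)C(C)C | intermediate
8 | 4-methyl-1-(triisopropylsilyloxy)-3-[(triisopropylsilyl)ethynyl]-4-vinylbicyclo[4.1.0]heptane (cyclopropane centres unspecified: both cis-fused diastereomers) | C1C2(O[Si](C(C)C)(C(C)C)C(C)C)CC2C[C@](C)(C=C)[C@H]1C#C[Si](C(C)C)(C(C)C)C(C)C | intermediate
9 | 9-borabicyclo[3.3.1]nonane | B1C2CCCC1CCC2 | starting material
10 | 1-bromo-2-methylprop-1-ene | CC(C)=CBr | starting material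
11 | B-alkyl-9-BBN from hydroboration of 8 | C1C2(O[Si](C(C)C)(C(C)C)C(C)C)CC2C[C@](C)(CCB3C4CCCC3CCC4)[C@H]1C#C[Si](C(C)C)(C(C)C)C(C)C | intermediate (not isolated)
12 | 4-methyl-4-(4-methylpent-3-enyl)-1-(triisopropylsilyloxy)-3-[(triisopropylsilyl)ethynyl]bicyclo[4.1.0]heptane | C1C2(O[Si](C(C)C)(C(C)C)C(C)C)CC2C[C@](C)(CCC=C(C)C)[C@H]1C#C[Si](C(C)C)(C(C)C)C(C)C | intermediate
13 | 3-chloro-5-methyl-5-(4-methylpent-3-enyl)-6-[(triisopropylsilyl)ethynyl]cycloheptan-1-one (C4 unspecified) | C1C(=O)CC(Cl)C[C@](C)(CCC=C(C)C)[C@H]1C#C[Si](C(C)C)(C(C)C)C(C)C | intermediate (not isolated)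
14 | 5-methyl-5-(4-methylpent-3-enyl)-6-[(triisopropylsilyl)ethynyl]cyclohept-2-en-1-one | C1C(=O)C=CC[C@](C)(CCC=C(C)C)[C@H]1C#C[Si](C(C)C)(C(C)C)C(C)C | intermediate
15 | 2-(chloromethyl)-3,5-dioxahex-1-ene | C=C(CCl)OCOC | starting material
16 | lithium α'-enolate of 14 | C1=C(O[Li])C=CC[C@](C)(CCC=C(C)C)[C@H]1C#C[Si](C(C)C)(C(C)C)C(C)C | intermediate (not isolated)
17 | 7-[2-(methoxymethoxy)allyl]-5-methyl-5-(4-methylpent-3-enyl)-6-[(triisopropylsilyl)ethynyl]cyclohept-2-en-1-one (C1 unspecified) | C=C(OCOC)CC1C(=O)C=CC[C@](C)(CCC=C(C)C)[C@H]1C#C[Si](C(C)C)(C(C)C)C(C)C | intermediate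
18 | 2-(hydroxymethyl) derivative of 17 (C1 unspecified) | C=C(OCOC)CC1C(=O)C(CO)=CC[C@](C)(CCC=C(C)C)[C@H]1C#C[Si](C(C)C)(C(C)C)C(C)C | intermediate
19 | 6-ethynyl-2-(hydroxymethyl)-7-[2-(methoxymethoxy)allyl]-5-methyl-5-(4-methylpent-3-enyl)cyclohept-2-en-1-one (C1 unspecified) | C=C(OCOC)CC1C(=O)C(CO)=CC[C@](C)(CCC=C(C)C)[C@H]1C#C | intermediate
20 | trilithio species (enolate, alkoxide, acetylide) of 19 | C=C(OCOC)CC1=C(O[Li])C(CO[Li])=CC[C@](C)(CCC=C(C)C)[C@H]1C#C[Li] | intermediate (not isolated)
21 | 1,7-cis isomer of 19 | C=C(OCOC)C[C@H]1C(=O)C(CO)=CC[C@](C)(CCC=C(C)C)[C@H]1C#C | intermediate (not isolated)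
22 | all-cis 6-ethynyl-2-(hydroxymethyl)-5-methyl-5-(4-methylpent-3-enyl)-7-(2-oxopropyl)cyclohept-2-en-1-one | CC(=O)C[C@H]1C(=O)C(CO)=CC[C@](C)(CCC=C(C)C)[C@H]1C#C | intermediate
23 | 3-methylbut-2-enoic acid | CC(C)=CC(=O)O | starting material
24 | (Z)-enol 3-methylbut-2-enoate with 4-methylpent-3-enyl side chain | CC(=O)C[C@H]1C(=O)C(CO)=CC[C@](C)(CCC=C(C)C)[C@H]1/C=C\OC(=O)C=C(C)C | intermediate
25 | CNP0283385.3 | CC(=O)C[C@H]1C(=O)C(CO)=CC[C@](C)(C/C=C/C(C)(C)OO)[C@H]1/C=C\OC(=O)C=C(C)C | target

**Totals.** Total steps: 13. Longest linear sequence: 12 steps (steps 1 and 3–13, from 1).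

**Steps most likely to fail**

Step 11 may suffer from poor facial selectivity of the protonation (the axial C6 chain can shield the face anti to the ethynyl group) or from competing γ-deprotonation at C5. If the proton enters syn to the ethynyl group, the same facial preference means that the alkylation of step 8 has already delivered the 1,7-cis isomer of 17, and the fallback keeps that configuration by avoiding every later base. Setting out from the cis isomer of 17, 1 M HCl in THF at 0 °C should give the cis diketone F1. Iodine and pyridine in CH2Cl2 should give the cis α-iodoenone F2. Stille coupling with Bu3SnCH2OH (Pd(PPh3)4, dioxane, 80 °C) should give the cis hydroxymethyl enone F3. AgF in MeOH followed by dilute HCl should remove the alkynyl silyl group, and the route is rejoined at 22.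

Step 9 may stall because conjugate addition of the amine catalyst to the hindered, α'-substituted seven-membered enone is slow and the catalytic cycle does not turn over. The fallback installs the hydroxymethyl group by cross-coupling before the alkylation. Setting out from 14, iodine and pyridine should give the α-iodoenone F4, and Stille coupling with Bu3SnCH2OH (Pd(PPh3)4, dioxane, 80 °C) the hydroxymethyl enone F5. Double deprotonation with LDA (alkoxide and α'-enolate) and alkylation with 15 then rejoins the route at 18.

Step 13 is expected to show poor regioselectivity, because hydrogen abstraction from the cis methyl group competes with abstraction from the allylic CH2 and gives the secondary hydroperoxide. The fallback fixes the oxygen at the tertiary carbon by ionic chemistry. Setting out from 24, Markovnikov hydroxyselenation (N-(phenylseleno)phthalimide, H2O, cat. camphorsulfonic acid, CH2Cl2) should give the β-hydroxy selenide F6. Oxidation with H2O2 and pyridine and syn-elimination of the selenoxide away from the carbinol carbon should give the tertiary (E)-allylic alcohol F7. Acid-catalysed exchange with 50% H2O2 (cat. H2SO4, Et2O, 0 °C), with kinetic capture of the allyl cation at its tertiary end, rejoins the route at 25.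

**Further compounds**

F1 | step 11 | cis 5-methyl-5-(4-methylpent-3-enyl)-7-(2-oxopropyl)-6-[(triisopropylsilyl)ethynyl]cyclohept-2-en-1-one | CC(=O)C[C@H]1C(=O)C=CC[C@](C)(CCC=C(C)C)[C@H]1C#C[Si](C(C)C)(C(C)C)C(C)C
F2 | step 11 | 2-iodo derivative of F1 | CC(=O)C[C@H]1C(=O)C(I)=CC[C@](C)(CCC=C(C)C)[C@H]1C#C[Si](C(C)C)(C(C)C)C(C)C
F3 | step 11 | 2-(hydroxymethyl) derivative of F1 | CC(=O)C[C@H]1C(=O)C(CO)=CC[C@](C)(CCC=C(C)C)[C@H]1C#C[Si](C(C)C)(C(C)C)C(C)C
F4 | step 9 | 2-iodo-5-methyl-5-(4-methylpent-3-enyl)-6-[(triisopropylsilyl)ethynyl]cyclohept-2-en-1-one | C1C(=O)C(I)=CC[C@](C)(CCC=C(C)C)[C@H]1C#C[Si](C(C)C)(C(C)C)C(C)C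
F5 | step 9 | 2-(hydroxymethyl)-5-methyl-5-(4-methylpent-3-enyl)-6-[(triisopropylsilyl)ethynyl]cyclohept-2-en-1-one | C1C(=O)C(CO)=CC[C@](C)(CCC=C(C)C)[C@H]1C#C[Si](C(C)C)(C(C)C)C(C)C
F6 | step 13 | β-hydroxy selenide of 24 (4-hydroxy-4-methyl-3-(phenylselanyl)pentyl side chain) | CC(=O)C[C@H]1C(=O)C(CO)=CC[C@](C)(CCC([Se]c2ccccc2)C(C)(C)O)[C@H]1/C=C\OC(=O)C=C(C)C
F7 | step 13 | tertiary (E)-allylic alcohol corresponding to 25 | CC(=O)C[C@H]1C(=O)C(CO)=CC[C@](C)(C/C=C/C(C)(C)O)[C@H]1/C=C\OC(=O)C=C(C)C
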